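The readings were computed for substances that don't exist; the scatter is artificial.

You start from a small charge of substrate and follow what fraction of it stands as target, on a clock set by the runs below.

| flask | substrate | coupling partner | precatalyst | remark | time |
|---|---|---|---|---|---|
| red | 28 mM | 24 mM | 2 mM | run made earlier |  |
| green | 44 mM | 24 mM | 2 mM | run made earlier |  |
| amber | 20 mM | 24 mM | 3 mM | run made earlier |  |
| flask | 20 mM | 24.0 mM | 2.0 mM |  | 15 d |

- red (time / d: target / %): 1.25: 0.5; 2.00: 6.1; 3.00: 11.9; 6.00: 15.0; 10.0: 8.4; 15.0: 3.0
- green (time / d: target / %): 1.25: 1.3; 2.00: 6.1; 3.00: 11.1; 6.00: 14.0; 10.0: 4.4; 15.0: 2.2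
- amber (time / d: target / %): 1.25: 3.8; 2.50: 15.3; 4.00: 23.4; 8.00: 13.3; 15.0: 5.1

(standard deviation of a reading: 1 percentage point)

1. the best time, 15 d at the latest, for target
2. the amount of target, in percent of the substrate charged, at that time
3. the first time at which target reaches 5.4 %, in the same percent, in d



Does the size of the charge move the early fraction? Green carries 1.57 times the substrate of red, yet at 2.00 d both read 6.1 %. So I read the flask's rise off red, which has the same precatalyst, and put the crossing just before 2.00 d.

Then how long does target last once it falls? Amber has the flask's substrate charge, though 1.50 times its precatalyst, and it drops from 13.3 % at 8.00 d to 5.1 % at 15.0 d. As a reading, that is a decay rate of 0.137 d⁻¹. Call the matching time the tail half-life, 5.06 d: the apparent first-order time in which target falls by half after its best.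

Is waiting worthwhile? The tail half-life, read from amber, is a third of the 15 d allowed, so I expect the best well inside the window.

The forecast gives 17.5 % at 5.5 d and 1.95 d for the crossing. Its loss rate lies slightly below mine: “At 20 mM the flask should lose target at about 0.13/d.” Carried to the end at my tail half-life, its best leaves 4.76 %.

The flask gives 18.1 % at 5.12 d, and crosses at 1.93 d.

    substrate + catalyst → catalyst + intermediate (k = 0.0110 M⁻¹ s⁻¹)
    coupling partner + catalyst + intermediate → catalyst + target (k = 0.0950 M⁻² s⁻¹)
    precatalyst ⇌ catalyst (K = 1.40, k = 4.90 × 10⁻⁶ s⁻¹)
    target → over-reaction product (k = 5.50 × 10⁻⁶ s⁻¹)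

At that best time the flask holds 58.0 % as intermediate and 18.1 % as target. Run from the flask's best to the end, the tail half-life gives 4.68 %, and the flask stands at 4.93 %. The neighbour flask with 0.50 mM of precatalyst goes from a best of 6.55 % to 5.64 % at the end, a fall worth 1.09 d of tail, with 60.6 % still intermediate.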